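The C2–C3 bond, between the acetoxy-bearing stereocentre of the tridecan-2-yl chain (C2) and the first methylene of the undecyl tail (C3), is the disconnection on which the route rests. A nickel hydride catalysed, enantioconvergent hydroalkylation joins 1-undecene to a racemic 1-bromoalkyl acetate that is formed in the flask from a bis-benzyl-protected (2,5-dihydroxy-3-methoxyphenyl)acetaldehyde and acetyl bromide. One operation forms the C2–C3 bond, funnels both enantiomers of the bromide into the (R) centre and installs the acetate. It exploits C2 with its acetoxy oxygen: the α-acyloxy radical is planar, and the ester carbonyl binds the chiral nickel centre. The benzene ring is only a protected spectator. The aldehyde derives from o-eugenol; hydrogenolysis ends the route.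

Key step: step 4

Assumption: the sense of induction of the chiral bis(oxazoline) ligand is not fixed here; the ligand enantiomer that gives the (R) acetate is to be chosen in a pilot run, with the configuration checked by Mosher ester analysis of the derived alcohol.

Step 1
Reactants: 1 o-eugenol (2-allyl-6-methoxyphenol)
Product: 2 2-allyl-6-methoxy-1,4-benzoquinone
Conditions: Fremy's salt (2.5 equiv), KH2PO4, H2O/acetone, 0 °C → rt
Reagents that add atoms: potassium nitrosodisulfonate (Fremy's salt), [K+].[K+].[O]N(S(=O)(=O)[O-])S(=O)(=O)[O-]
Why: Teuber oxidation, in which the phenoxyl radical is trapped by a second nitroxyl at the free para position (both ortho positions carry allyl or OMe), should give the p-quinone without touching the allyl group.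

Step 2
Reactants: 2 2-allyl-6-methoxy-1,4-benzoquinone
Product: 4 1-allyl-2,5-bis(benzyloxy)-3-methoxybenzene, via hydroquinone 3 (not isolated)
Conditions: Na2S2O4, THF/H2O, rt, Ar; then aq. KOH, Bu4NBr (cat.), BnBr (3 equiv), rt
Reagents that add atoms: benzyl bromide, BrCc1ccccc1
Why: Reductive alkylation of a quinone, in which dithionite reduces 2 to hydroquinone 3 and both phenoxides are O-benzylated under phase-transfer Williamson conditions while excess dithionite suppresses re-oxidation.

Step 3
Reactants: 4 1-allyl-2,5-bis(benzyloxy)-3-methoxybenzene
Product: 6 2-[2,5-bis(benzyloxy)-3-methoxyphenyl]acetaldehyde, via diol 5 (not isolated)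
Conditions: OsO4 (2 mol%), NaIO4 (4 equiv), 2,6-lutidine, dioxane/H2O (3:1), rt; short silica plug, used at once
Reagents that add atoms: osmium tetroxide (catalytic oxygen carrier), O=[Os](=O)(=O)=O; sodium periodate (terminal oxygen source), [Na+].[O-]I(=O)(=O)=O
Why: Lemieux–Johnson oxidation, in which osmium-catalysed dihydroxylation of the only alkene and periodate glycol cleavage release the arylacetaldehyde, with 2,6-lutidine suppressing over-oxidation and the fully etherified arene inert to periodate.

Step 4
Reactants: 6 2-[2,5-bis(benzyloxy)-3-methoxyphenyl]acetaldehyde; 7 1-undecene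
Product: 9 (R)-1-[2,5-bis(benzyloxy)-3-methoxyphenyl]tridecan-2-yl acetate, via rac-bromo acetate 8 (not isolated)
Conditions: AcBr (1.1 equiv), CH2Cl2, −20 → 0 °C, volatiles removed; then NiBr2·glyme (10 mol%), chiral bis(oxazoline) L* (12 mol%), 7 (1.5 equiv), (EtO)2MeSiH (2 equiv), K3PO4·H2O (2.5 equiv), iPr2O/DMA, 0 °C
Reagents that add atoms: acetyl bromide, CC(Br)=O
Why: This is the nickel-catalysed enantioconvergent reductive hydroalkylation of an olefin with a racemic 1-bromoalkyl ester, run in its known four-component form (aldehyde, acyl bromide, olefin, hydrosilane); acetyl bromide first adds across the C=O of 6 to give racemic 8. The L*Ni–H species formed from silane and phosphate inserts 7 with anti-Markovnikov regiochemistry to give a primary undecyl–nickel species, while bromine abstraction from either enantiomer of 8 gives the same planar α-acetoxyalkyl radical, which is captured at nickel and joined to the undecyl group by reductive elimination. No ring is closed. The single new stereocentre C2 is set by the chiral bis(oxazoline) ligand (catalyst control), aided by coordination of the acetate carbonyl to nickel, so the configuration of 8 is irrelevant. The step needs regioselectivity for the terminal alkene carbon, which the monosubstituted olefin secures, and chemoselectivity for C–C coupling over loss of HBr to the enol acetate or C–Br reduction, for which the mild heterogeneous base, the low temperature and the immediate use of 8 are chosen; the benzyl and methyl aryl ethers are inert.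

Step 5
Reactants: 9 (R)-1-[2,5-bis(benzyloxy)-3-methoxyphenyl]tridecan-2-yl acetate
Product: 10 (R)-1-(2,5-dihydroxy-3-methoxyphenyl)tridecan-2-yl acetate (CNP0331604.1)
Conditions: H2 (1 atm), 10% Pd/C, EtOAc, rt; filtration and concentration under Ar
Reagents that add atoms: none
Why: Catalytic hydrogenolysis of the two aryl benzyl ethers under neutral, aprotic conditions should leave the non-benzylic secondary acetate, the aryl methyl ether and the stereocentre untouched.

Compound list
1 | o-eugenol (2-allyl-6-methoxyphenol) | C=CCc1cccc(OC)c1O | starting material
2 | 2-allyl-6-methoxy-1,4-benzoquinone | C=CCC1=CC(=O)C=C(OC)C1=O | intermediate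
3 | 2-allyl-6-methoxybenzene-1,4-diol (hydroquinone, not isolated) | C=CCc1cc(O)cc(OC)c1O | intermediate
4 | 1-allyl-2,5-bis(benzyloxy)-3-methoxybenzene | C=CCc1cc(OCc2ccccc2)cc(OC)c1OCc1ccccc1 | intermediate
5 | rac-3-[2,5-bis(benzyloxy)-3-methoxyphenyl]propane-1,2-diol (not isolated) | OCC(O)Cc1cc(OCc2ccccc2)cc(OC)c1OCc1ccccc1 | intermediate
6 | 2-[2,5-bis(benzyloxy)-3-methoxyphenyl]acetaldehyde | O=CCc1cc(OCc2ccccc2)cc(OC)c1OCc1ccccc1 | intermediate
7 | 1-undecene | C=CCCCCCCCCC | starting material
8 | rac-1-bromo-2-[2,5-bis(benzyloxy)-3-methoxyphenyl]ethyl acetate (not isolated) | CC(=O)OC(Br)Cc1cc(OCc2ccccc2)cc(OC)c1OCc1ccccc1 | intermediate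
9 | (R)-1-[2,5-bis(benzyloxy)-3-methoxyphenyl]tridecan-2-yl acetate | CCCCCCCCCCC[C@H](Cc1cc(OCc2ccccc2)cc(OC)c1OCc1ccccc1)OC(C)=O | intermediate
10 | (R)-1-(2,5-dihydroxy-3-methoxyphenyl)tridecan-2-yl acetate (CNP0331604.1) | CCCCCCCCCCC[C@H](Cc1cc(O)cc(OC)c1O)OC(C)=O | target

Total step count: 5
Longest linear sequence: 5 steps (1 → 2 → 4 → 6 → 9 → 10)

Steps most likely to fail

Step 4 (key step). The bromo acetate may lose HBr towards the conjugated enol acetate, its C–Br bond may be reduced by the nickel hydride, or the small acetyl group may give insufficient enantioinduction. The fallback makes the same C2–C3 bond by a two-electron, catalytic enantioselective dialkylzinc addition. It sets out from 7 and 6. Hydroboration of 7 with Et2BH should give diethyl(undecyl)borane F1. Boron–zinc exchange with neat Et2Zn, followed by removal of Et3B and excess Et2Zn in vacuo, should give diundecylzinc F2. Addition of F2 to 6 in toluene at −20 °C with Ti(OiPr)4 and a catalytic chiral trans-1,2-bis(trifluoromethanesulfonamido)cyclohexane should give (R)-1-[2,5-bis(benzyloxy)-3-methoxyphenyl]tridecan-2-ol F3. The ligand enantiomer that directs alkyl transfer to the Re face of the aldehyde is needed, expected by analogy to be the (1S,2S) ligand. Acetylation (Ac2O, pyridine, DMAP) returns to the route at 9.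

Step 3. The electron-rich arylacetaldehyde may enolise and self-condense, or be over-oxidised, during cleavage and isolation. The fallback stores the carbon skeleton at the alcohol oxidation level. It sets out from 4. Ozonolysis (CH2Cl2/MeOH, −78 °C, Sudan III end-point) with NaBH4 work-up in the same flask should give the stable 2-[2,5-bis(benzyloxy)-3-methoxyphenyl]ethanol F4. Dess–Martin oxidation (NaHCO3, CH2Cl2) immediately before the coupling returns to the route at 6, used as a filtered solution.

Step 2. Dithionite may consume benzyl bromide, the hindered phenoxide between OMe and allyl may alkylate sluggishly, and the hydroquinone dianion may re-oxidise. The fallback traps the hydroquinone as an air-stable ester before benzylation. It sets out from 2. Reductive acetylation (Zn dust, Ac2O, NaOAc, rt) should give 2-allyl-6-methoxy-1,4-phenylene diacetate F5, which can be purified. Treatment with K2CO3 and BnBr in MeOH/DMF at 50 °C under Ar cleaves the aryl acetates by methanolysis and benzylates each phenoxide as it forms, returning to the route at 4.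

Further compounds
F1 | step 4 | diethyl(undecyl)borane | CCCCCCCCCCCB(CC)CC
F2 | step 4 | diundecylzinc | CCCCCCCCCCC[Zn]CCCCCCCCCCC
F3 | step 4 | (R)-1-[2,5-bis(benzyloxy)-3-methoxyphenyl]tridecan-2-ol | CCCCCCCCCCC[C@H](Cc1cc(OCc2ccccc2)cc(OC)c1OCc1ccccc1)O
F4 | step 3 | 2-[2,5-bis(benzyloxy)-3-methoxyphenyl]ethanol | OCCc1cc(OCc2ccccc2)cc(OC)c1OCc1ccccc1
F5 | step 2 | 2-allyl-6-methoxy-1,4-phenylene diacetate | C=CCc1cc(OC(C)=O)cc(OC)c1OC(C)=O
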